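## Structural features

The target 16 is a C15 sesquiterpenoid chain joined through a ketone carbonyl (C1) to a single benzene ring, a 2,4-dihydroxyphenyl unit; there is no other ring. C3 of the chain is an all-carbon quaternary stereocentre of R configuration. It carries a methyl group, a vinyl group, the C2 methylene that leads to the carbonyl, and a 4,8-dimethylnona-3,7-dienyl (homogeranyl) chain with a 6E trisubstituted alkene and a terminal isopropylidene. It is the only stereocentre, so no neighbouring stereocentre or nearby heteroatom can relay stereochemical information, and its four substituents are hydrocarbon groups of similar size. Fragile elements are the 1,5-diene (acid-triggered hydration or cyclisation), the free resorcinol, and, in intermediates, any aldehyde at C1. Such an aldehyde sits five atoms from C6=C7 and is a citronellal-type substrate for carbonyl-ene closure, made easier by the quaternary C3. The real difficulty is to set this isolated quaternary centre enantioselectively while telling a methyl group from a CH2 chain. The key step uses the fact that C3 is β to the carbonyl carbon C1, and that C3 of (2E,6E)-farnesal already holds the methyl group and the homogeranyl chain in a fixed geometry. Conjugate addition of nitromethane at C3 supplies the one missing carbon, which later becomes the internal vinyl CH, while C1 stays an aldehyde for attachment of the benzene ring.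

## Logic of the disconnections

16 from 15. The two phenolic O–CH2 bonds are cut, so both hydroxyl groups are carried as methoxymethyl acetals. Free phenols would quench the organometallic reagent needed further back. The gain is a robust ether that also chelates lithium. The demand is a final cleavage mild enough for the 1,5-diene and the vinyl group.

15 from 14. No bond is cut; the ketone is traced to the secondary alcohol. This lets the aryl–carbonyl bond come from addition to an aldehyde, with no acyl derivative to prepare. The forward oxidation must be neutral and leave three alkenes alone. The carbinol configuration in 14 is irrelevant.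

14 from 10 and 13. The C1–C(aryl) bond is cut. It is the only bond between the terpenoid and aromatic halves, so the cut is convergent and leaves a C17 aldehyde and a one-ring nucleophile. 13 is traced to 12 and 12 to 11, because the metal must sit para to one oxygen and ortho to the other. Only bromine–lithium exchange guarantees that; deprotonation would go between the two oxygens. The forward addition must be faster than enolisation of 10 at C2.

10 from 9, and 9 from 8. 10 is 9 at the aldehyde oxidation level. In 9 the C=CH2 bond of the vinyl group is cut (carbonyl olefination), which leads back to a formyl group on the quaternary carbon. With the C1 hydroxyl present, that aldehyde exists as the five-membered hemiacetal 8. The gain is that the vinyl group shrinks to a one-carbon substituent on C3. The demand is that the hindered, ring-closed carbonyl still reacts with the ylide. Nothing can epimerise because C3 has no hydrogen.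

8 from 5 (through 7 and 6). No skeletal bond is cut; the formyl carbon is traced to a nitromethyl carbon. This makes the one-carbon substituent on C3 available as a stabilised nucleophile. The forward conversion must be non-oxidising and close to neutral because of the alkenes.

5 from 4. The C1 alcohol is traced to the aldehyde. Reduction is how C1 is masked while the nitromethyl group is converted. An acetal at C1 was weighed and set aside for two reasons. Forming and hydrolysing it would expose a δ,ε-unsaturated aldehyde with a quaternary C3 to acid (carbonyl-ene closure onto C6=C7). An acetal is also at risk in the aqueous titanium medium. The masking costs the same number of steps either way. The demand is that hydride leaves the nitro group alone.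

4 from 2 and 3. The bond between C3 and the nitromethyl carbon is cut. This is the strategic cut: it removes the only stereocentre and returns an intact C15 skeleton plus a one-carbon reagent. The demand is heavy. The forward addition must choose one face of a β,β-disubstituted enal, and must do so before the 2E geometry, which distinguishes methyl from chain, is lost.

2 from 1. No skeletal bond is cut; the enal is traced to the allylic alcohol. The forward oxidation must be free of acid and base so that the 2E alkene is delivered geometrically pure.

## Other disconnections considered

Alternative 1: The cut is the bond between C3 and C2, with C2 and C1 written as an alkyne.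
- **Forward step.** Farnesyl diethyl phosphate A1 (one step from 1) would react with the alkynylalane A3, made in the flask from the aryl acetylene A2 and i-Bu2AlH. A chiral NHC–copper catalyst (CuCl2·2H2O with a sulfonate-bearing chiral imidazolinium salt) would direct SN2' substitution at the γ-carbon to give the enyne A4. A4 has the same spatial arrangement as 16 although its descriptor is 3S.
- **In favour.** One step makes the stereocentre, the vinyl group (by allylic transposition) and the link to the aromatic half. An allylic phosphate cannot scramble its 2E geometry the way an iminium ion can, so on security of the geometric information this plan is better than the chosen one. It is also shorter, about four or five steps in the longest line against nine, which is a clear advantage in step economy.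
- **Against it here.** A4 must still be hydrated with the carbonyl at the aryl-bearing carbon. Its alkyne is part of a 1,4-enyne (with the vinyl group) and of a 1,6-enyne (with C6=C7). Carbophilic hydration catalysts such as Ph3PAuNTf2 or Hg(OTf)2 are the ones expected to trigger enyne cycloisomerisation or alkene oxymetalation. Once the ortho silyl ether is lost, the phenol can close onto the alkyne to give a benzofuran. A2 needs about three steps from 11.
- **Comparison.** Structurally both plans read the stereocentre from the 2E alkene of a farnesyl unit, so they are equal there. Mechanistically this one relies on ligand-controlled copper–alkynyl delivery anti to the leaving group, the chosen one on face shielding of an iminium ion; both reaction types are established for trisubstituted substrates. The chosen plan keeps every later step within routine carbonyl chemistry, whereas alternative 1 moves the main risk to the step after its key step.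

Alternative 2: No skeletal bond of 16 is formed in the key step. Retrosynthetically a bond is added between the C3 methyl carbon and C1, giving the tertiary cyclobutanol A6.
- **Forward step.** [Rh(OH)(cod)]2 with a chiral bisphosphine such as DTBM-SEGPHOS, as the enantiomer that gives the 3R ketone, would form the monovalent rhodium alkoxide of A6. β-Carbon elimination of one of the two enantiotopic ring bonds and protonation of the primary alkylrhodium would give A7, the same compound as 15. A6 would come from (E)-β-farnesene A5 in about three steps: ketene cycloaddition at the 1,1-disubstituted alkene, dechlorination, and addition of 13.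
- **In favour.** The aryl ketone appears at the right oxidation level, and the methyl group and the stereocentre are made in the same step. The precursor is achiral and its stereochemical outcome does not depend on any alkene geometry; on that point it is better than the chosen plan. About six steps in all would suffice, so it is also better in step economy.
- **Against it here.** A ketene would have to pick one of four alkenes in A5. The catalyst would have to distinguish vinyl from a CH2CH2 chain on the ring carbon opposite the carbinol, two groups of similar size. The alkylrhodium intermediate lies next to the vinyl group and five atoms from C6=C7, so alkene insertion or a 1,4-rhodium shift to the aryl ring could compete with protonation.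
- **Comparison.** The chosen plan has a longer endgame but a key step of a type already used to build acyclic quaternary centres from enals. Alternative 2 is shorter but rests on a selectivity without close analogy for this substitution pattern.

Alternative 3: The cut is the C5–C6 bond between the chain CH2 and the alkene CH.
- **Forward step.** A chiral copper hydride (Cu(OAc)2, the DTBM-SEGPHOS enantiomer selected for the 3R product, a hydrosilane) would add anti-Markovnikov to one of the two enantiotopic vinyl groups of the divinyl silyl ether A8. Pd(OAc)2 with a biaryl phosphine would couple the primary alkylcopper with the (E)-alkenyl iodide A9 to give A10, the silyl ether of 9.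
- **In favour.** The stereocentre comes from group selection at a symmetric carbon, independent of alkene geometry at the prochiral centre. The 6E alkene arrives preformed in A9, which is as good as taking it from 1. A10 is one desilylation from 9, so the endgame equals that of the chosen plan, and nitro chemistry, the Nef reaction and the Wittig step are avoided, which is better in functional-group handling.
- **Against it here.** Hydrocupration of an unactivated terminal alkene is slow. The resulting primary alkylcopper is not itself stereogenic, so all induction must come from choosing between two vinyl groups whose surroundings differ only as methyl against CH2CH2OSi. Double functionalisation of both vinyl groups is a further risk. A8 and A9 each need several steps.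
- **Comparison.** The chosen plan takes the whole C15 skeleton from 1, so alternative 3 offers no gain in step count. Mechanistically it trades an iminium face selection with direct analogy for a desymmetrisation with little.

Key step: step 2

Assumption: geometrically pure (2E,6E)-farnesol is used, and the (S)-configured catalyst is taken to give the 3R centre as the face-shielding model predicts; if the sense proved opposite, the (R)-catalyst would be used with nothing else changed.

## Route

Step 1
Reactants: 1 (2E,6E)-farnesol
Product: 2 (2E,6E)-farnesal
Conditions: activated MnO2 (15 equiv), CH2Cl2, 20 °C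
Reagents that add atoms: none
Why: Oxidation of a primary allylic alcohol with activated MnO2 is heterogeneous and neutral, stops at the enal and leaves isolated alkenes alone. The absence of acid or base should preserve the 2E geometry that later encodes the stereocentre.

Step 2
Reactants: 2 (2E,6E)-farnesal; 3 nitromethane
Product: 4 (3R,6E)-3,7,11-trimethyl-3-(nitromethyl)dodeca-6,10-dienal
Conditions: (S)-2-[diphenyl(trimethylsilyloxy)methyl]pyrrolidine (20 mol %), PhCO2H (20 mol %), 3 (20 equiv), MeOH, 20 °C
Reagents that add atoms: none
Why: Condensation of 2 with the secondary amine gives the s-trans (E)-iminium ion, in which the 2E alkene places the methyl group cis and the homogeranyl chain trans to the iminium carbon. The diphenyl(trimethylsilyloxy)methyl group covers one face of this planar cation, so the nitronate of 3 should add to C3 from the open face and form the C3–CH2NO2 bond; hydrolysis of the resulting enamine releases 4 and the catalyst. The closest known reaction type is the diarylprolinol silyl ether-catalysed Michael addition of nitromethane to β,β-disubstituted enals that gives all-carbon quaternary centres. No ring is closed. The single new stereocentre (C3) is set by the catalyst, which chooses the face, together with the fixed 2E geometry of the substrate, which decides which substituent lies on which side; with the (S)-catalyst the shielding model predicts 3R. The step needs 1,4- over 1,2-addition, secured by iminium activation of the β-carbon, and enantioface selectivity, which requires C–C bond formation to outpace E/Z scrambling through the dienamine; the large excess of 3 and a weak carboxylic acid as the only co-catalyst serve that purpose. Nitromethane is small enough to reach the fully substituted β-carbon, and the isolated C6=C7 and C10=C11 alkenes are not electrophilic and should stay untouched.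

Step 3
Reactants: 4 (3R,6E)-3,7,11-trimethyl-3-(nitromethyl)dodeca-6,10-dienal
Product: 5 (3R,6E)-3,7,11-trimethyl-3-(nitromethyl)dodeca-6,10-dien-1-ol
Conditions: NaBH4 (1.0 equiv), MeOH, 0 °C; aq. NH4Cl
Reagents that add atoms: none
Why: Borohydride reduction of the aldehyde is chemoselective over an aliphatic nitro group. It removes the δ,ε-unsaturated aldehyde that is prone to acid-catalysed carbonyl-ene closure and provides the hydroxyl group that will hold the Nef product as a lactol; the quaternary centre cannot epimerise.

Step 4
Reactants: 5 (3R,6E)-3,7,11-trimethyl-3-(nitromethyl)dodeca-6,10-dien-1-ol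
Product: 8 (3R)-3-[(3E)-4,8-dimethylnona-3,7-dien-1-yl]-3-methyloxolan-2-ol as a mixture of anomers, via sodium nitronate 6 (not isolated), via hydroxy aldehyde 7 (not isolated)
Conditions: NaOMe (2.2 equiv), MeOH, 0 °C; then added to aq. TiCl3 (4.5 equiv)/NH4OAc buffer (pH 5–6), H2O–MeOH, 0 → 20 °C
Reagents that add atoms: water, O
Why: This is a Nef reaction in its reductive titanium variant: the pre-formed nitronate 6 is reduced at nitrogen by trivalent titanium and the C=N bond is hydrolysed to the aldehyde 7, which closes to the five-membered lactol 8 (5-exo-trig, helped by the gem-disubstitution at C3). The acetate buffer keeps the medium near pH 5–6 so the 1,5-diene is not protonated, and no oxidant is present that could attack the alkenes.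

Step 5
Reactants: 8 (3R)-3-[(3E)-4,8-dimethylnona-3,7-dien-1-yl]-3-methyloxolan-2-ol
Product: 9 (3R,6E)-3-ethenyl-3,7,11-trimethyldodeca-6,10-dien-1-ol
Conditions: Ph3PCH3Br (3.5 equiv), KOtBu (3.3 equiv), THF, 0 °C; then 8, 0 → 50 °C
Reagents that add atoms: methyltriphenylphosphonium bromide, C[P+](c1ccccc1)(c1ccccc1)c1ccccc1.[Br-]
Why: Wittig methylenation of a lactol: the first equivalent of ylide deprotonates the hemiacetal, whose alkoxide opens to the aldehyde that is trapped by further ylide. The aldehyde is neopentylic and has no α-hydrogen, so neither epimerisation nor aldol reaction can compete, and excess ylide with gentle warming should overcome the hindrance.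

Step 6
Reactants: 9 (3R,6E)-3-ethenyl-3,7,11-trimethyldodeca-6,10-dien-1-ol
Product: 10 (3R,6E)-3-ethenyl-3,7,11-trimethyldodeca-6,10-dienal
Conditions: Dess–Martin periodinane (1.3 equiv), NaHCO3 (4 equiv), CH2Cl2, 0 → 20 °C
Reagents that add atoms: none
Why: Dess–Martin oxidation of the primary alcohol under hydrogencarbonate buffer gives the aldehyde without over-oxidation and without acid, which matters because 10 is a citronellal-type aldehyde that could cyclise onto C6=C7. The alkenes and the quaternary centre are inert.

Step 7
Reactants: 11 4-bromoresorcinol (4-bromobenzene-1,3-diol)
Product: 12 1-bromo-2,4-bis(methoxymethoxy)benzene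
Conditions: MOMCl (2.6 equiv), iPr2NEt (3.2 equiv), CH2Cl2, 0 → 20 °C
Reagents that add atoms: chloromethyl methyl ether, COCCl
Why: Base-mediated O-alkylation of both phenols. The acetal ethers tolerate organolithium reagents and the ortho one stabilises the aryllithium by chelation, whereas silyl ethers would be prone to an anionic oxygen-to-carbon silyl shift.

Step 8
Reactants: 12 1-bromo-2,4-bis(methoxymethoxy)benzene; 10 (3R,6E)-3-ethenyl-3,7,11-trimethyldodeca-6,10-dienal
Product: 14 (1RS,3R,6E)-1-[2,4-bis(methoxymethoxy)phenyl]-3-ethenyl-3,7,11-trimethyldodeca-6,10-dien-1-ol, via aryllithium 13 (not isolated)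
Conditions: 12 (1.3 equiv), n-BuLi (1.25 equiv), THF, −78 °C; then 10, −78 → −40 °C; aq. NH4Cl
Reagents that add atoms: none
Why: Bromine–lithium exchange fixes the metal at the former C–Br position, and the aryllithium 13 then adds 1,2 to the aldehyde at low temperature, faster than enolisation at C2. The new carbinol centre forms without control, which is harmless because it is oxidised in step 9.

Step 9
Reactants: 14 (1RS,3R,6E)-1-[2,4-bis(methoxymethoxy)phenyl]-3-ethenyl-3,7,11-trimethyldodeca-6,10-dien-1-ol
Product: 15 (3R,6E)-1-[2,4-bis(methoxymethoxy)phenyl]-3-ethenyl-3,7,11-trimethyldodeca-6,10-dien-1-one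
Conditions: Dess–Martin periodinane (1.3 equiv), NaHCO3 (4 equiv), CH2Cl2, 0 → 20 °C
Reagents that add atoms: none
Why: Dess–Martin oxidation of the secondary benzylic alcohol to the aryl ketone. The neutral conditions should leave the acetals, the alkenes and the non-enolisable C3 centre untouched.

Step 10
Reactants: 15 (3R,6E)-1-[2,4-bis(methoxymethoxy)phenyl]-3-ethenyl-3,7,11-trimethyldodeca-6,10-dien-1-one
Product: 16 (3R,6E)-1-(2,4-dihydroxyphenyl)-3-ethenyl-3,7,11-trimethyldodeca-6,10-dien-1-one
Conditions: HCl (2 M aq., 6 equiv), MeOH, 25–35 °C
Reagents that add atoms: none
Why: Acid-catalysed methanolysis of the two aryl methoxymethyl acetals; protonation of an acetal oxygen is far easier than protonation of a trisubstituted alkene at this acidity. The acyl group deactivates the ring toward the released formaldehyde equivalent, which methanol traps, and the C3 centre is remote from the reacting sites.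

## Compound list

1 | (2E,6E)-farnesol, (2E,6E)-3,7,11-trimethyldodeca-2,6,10-trien-1-ol | OC/C=C(\C)CC/C=C(\C)CCC=C(C)C | starting material
2 | (2E,6E)-farnesal, (2E,6E)-3,7,11-trimethyldodeca-2,6,10-trienal | O=C/C=C(\C)CC/C=C(\C)CCC=C(C)C | intermediate
3 | nitromethane | C[N+](=O)[O-] | starting material
4 | (3R,6E)-3,7,11-trimethyl-3-(nitromethyl)dodeca-6,10-dienal | [O-][N+](=O)C[C@](C)(CC/C=C(\C)CCC=C(C)C)CC=O | intermediate
5 | (3R,6E)-3,7,11-trimethyl-3-(nitromethyl)dodeca-6,10-dien-1-ol | [O-][N+](=O)C[C@](C)(CC/C=C(\C)CCC=C(C)C)CCO | intermediate
6 | sodium nitronate (aci-nitro salt) of 5 | [Na+].[O-][N+]([O-])=C[C@](C)(CC/C=C(\C)CCC=C(C)C)CCO | intermediate (not isolated)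
7 | (2R,5E)-2-(2-hydroxyethyl)-2,6,10-trimethylundeca-5,9-dienal | O=C[C@](C)(CC/C=C(\C)CCC=C(C)C)CCO | intermediate (not isolated)
8 | (3R)-3-[(3E)-4,8-dimethylnona-3,7-dien-1-yl]-3-methyloxolan-2-ol, both anomers | OC1[C@](C)(CC/C=C(\C)CCC=C(C)C)CCO1 | intermediate
9 | (3R,6E)-3-ethenyl-3,7,11-trimethyldodeca-6,10-dien-1-ol | C=C[C@](C)(CC/C=C(\C)CCC=C(C)C)CCO | intermediate
10 | (3R,6E)-3-ethenyl-3,7,11-trimethyldodeca-6,10-dienal | C=C[C@](C)(CC/C=C(\C)CCC=C(C)C)CC=O | intermediate
11 | 4-bromoresorcinol, 4-bromobenzene-1,3-diol | Oc1ccc(Br)c(O)c1 | starting material
12 | 1-bromo-2,4-bis(methoxymethoxy)benzene | COCOc1ccc(Br)c(OCOC)c1 | intermediate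
13 | [2,4-bis(methoxymethoxy)phenyl]lithium | [Li]c1ccc(OCOC)cc1OCOC | intermediate (not isolated)
14 | (1RS,3R,6E)-1-[2,4-bis(methoxymethoxy)phenyl]-3-ethenyl-3,7,11-trimethyldodeca-6,10-dien-1-ol | C=C[C@](C)(CC/C=C(\C)CCC=C(C)C)CC(O)c1ccc(OCOC)cc1OCOC | intermediate
15 | (3R,6E)-1-[2,4-bis(methoxymethoxy)phenyl]-3-ethenyl-3,7,11-trimethyldodeca-6,10-dien-1-one | C=C[C@](C)(CC/C=C(\C)CCC=C(C)C)CC(=O)c1ccc(OCOC)cc1OCOC | intermediate
16 | (3R,6E)-1-(2,4-dihydroxyphenyl)-3-ethenyl-3,7,11-trimethyldodeca-6,10-dien-1-one | C=C[C@](C)(CC/C=C(\C)CCC=C(C)C)CC(=O)c1ccc(O)cc1O | target

## Step count and least certain steps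

Total step count: 10. Longest linear sequence: 9 steps (from 1 through steps 1–6 and 8–10 to 16); step 7 is the one-step side branch.

**Step 2 (key step).**
- **Risk.** The most likely failure is erosion of enantioface control. The (2E)- and (2Z)-iminium ions can interconvert through the dienamine faster than the nitronate adds. The two β-substituents differ only as CH3 against CH2R, so equilibrated ions would be poorly discriminated. Slow addition at the fully substituted β-carbon and retro-Michael cleavage are secondary risks.
- **Fallback.** It sets out from 2 and moves the stereocontrol to a covalently bound auxiliary on a substrate that cannot scramble its alkene.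
  - Pinnick oxidation (NaClO2, NaH2PO4, 2-methylbut-2-ene, t-BuOH/H2O) would give (2E,6E)-farnesoic acid F1.
  - Activation with pivaloyl chloride/Et3N and reaction with the lithium salt of (S)-4-phenyloxazolidin-2-one would give the N-enoyl oxazolidinone F2.
  - Conjugate addition of vinylmagnesium bromide with CuBr·SMe2 in THF at −40 to −15 °C would give the adduct F3. The magnesium chelate holds the s-cis enoyl unit and the phenyl group blocks one face; the (S)-auxiliary is predicted to give 3R. Diastereomers can be separated here.
  - LiBH4 in wet Et2O would remove the auxiliary reductively and return the route to 9. Steps 2–5 are replaced by four steps.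

**Step 4.**
- **Risk.** The reductive Nef reaction may stop at the oxime stage with this neopentylic carbon, or divert to the nitrile. If buffering is lost, the Lewis-acidic aqueous titanium medium may attack the diene.
- **Fallback.** It sets out from 5 and divides the conversion into two discrete, titanium-free stages. Mild reduction with SnCl2·2H2O, PhSH and Et3N in MeCN would give the hydroxy oxime F4 on purpose. Transoximation with aqueous glyoxylic acid buffered by NaOAc would release the aldehyde, which closes to 8, where the route is rejoined.

**Step 5.**
- **Risk.** Ring opening of the gem-disubstituted lactol may be sluggish and attack at the neopentylic carbonyl slow, so the lactol may persist or decompose on forcing.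
- **Fallback.** It sets out from 5 and removes the ring-closing hydroxyl. Silylation (t-BuMe2SiCl, imidazole, DMF) would give the silyl ether F5. The Nef reaction under the conditions of step 4 would give the open-chain aldehyde F6, which cannot form a lactol. Wittig methylenation would give the silyl ether F7 (the same structure as A10), and Bu4NF in THF would return the route to 9. This costs two extra steps.

**Step 10.**
- **Risk.** Acid may add methanol or water to the trisubstituted alkenes, start cation–olefin cyclisation, or let the released formaldehyde equivalent attack the ring before the non-chelated para acetal is cleaved.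
- **Fallback.** It sets out from 11 and changes the protecting group so that the last step is not acidic.
  - Allylation (allyl bromide, K2CO3, acetone) would give 1-bromo-2,4-bis(prop-2-en-1-yloxy)benzene F8.
  - Bromine–lithium exchange with n-BuLi at −78 °C, kept cold to prevent cyclisation onto the allyl ether, would give the aryllithium F9.
  - Addition to 10 would give the alcohol F10, and Dess–Martin oxidation the ketone F11.
  - Deallylation with Pd(PPh3)4 (5 mol %) and morpholine in THF at 20 °C would return the route to 16.

## Further compounds

F1 | step 2 | (2E,6E)-3,7,11-trimethyldodeca-2,6,10-trienoic acid | OC(=O)/C=C(\C)CC/C=C(\C)CCC=C(C)C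
F2 | step 2 | (4S)-4-phenyl-3-[(2E,6E)-3,7,11-trimethyldodeca-2,6,10-trienoyl]-1,3-oxazolidin-2-one | O=C(/C=C(\C)CC/C=C(\C)CCC=C(C)C)N1C(=O)OC[C@@H]1c1ccccc1
F3 | step 2 | (4S)-3-[(3R,6E)-3-ethenyl-3,7,11-trimethyldodeca-6,10-dienoyl]-4-phenyl-1,3-oxazolidin-2-one | C=C[C@](C)(CC/C=C(\C)CCC=C(C)C)CC(=O)N1C(=O)OC[C@@H]1c1ccccc1
F4 | step 4 | (2R,5E)-2-(2-hydroxyethyl)-2,6,10-trimethylundeca-5,9-dienal oxime | ON=C[C@](C)(CC/C=C(\C)CCC=C(C)C)CCO
F5 | step 5 | tert-butyldimethyl{[(3R,6E)-3,7,11-trimethyl-3-(nitromethyl)dodeca-6,10-dien-1-yl]oxy}silane | [O-][N+](=O)C[C@](C)(CC/C=C(\C)CCC=C(C)C)CCO[Si](C)(C)C(C)(C)C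
F6 | step 5 | (2R,5E)-2-{2-[(tert-butyldimethylsilyl)oxy]ethyl}-2,6,10-trimethylundeca-5,9-dienal | O=C[C@](C)(CC/C=C(\C)CCC=C(C)C)CCO[Si](C)(C)C(C)(C)C
F7 | step 5 | tert-butyl{[(3R,6E)-3-ethenyl-3,7,11-trimethyldodeca-6,10-dien-1-yl]oxy}dimethylsilane | C=C[C@](C)(CC/C=C(\C)CCC=C(C)C)CCO[Si](C)(C)C(C)(C)C
F8 | step 10 | 1-bromo-2,4-bis(prop-2-en-1-yloxy)benzene | C=CCOc1ccc(Br)c(OCC=C)c1
F9 | step 10 | [2,4-bis(prop-2-en-1-yloxy)phenyl]lithium | [Li]c1ccc(OCC=C)cc1OCC=C
F10 | step 10 | (1RS,3R,6E)-1-[2,4-bis(prop-2-en-1-yloxy)phenyl]-3-ethenyl-3,7,11-trimethyldodeca-6,10-dien-1-ol | C=C[C@](C)(CC/C=C(\C)CCC=C(C)C)CC(O)c1ccc(OCC=C)cc1OCC=C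
F11 | step 10 | (3R,6E)-1-[2,4-bis(prop-2-en-1-yloxy)phenyl]-3-ethenyl-3,7,11-trimethyldodeca-6,10-dien-1-one | C=C[C@](C)(CC/C=C(\C)CCC=C(C)C)CC(=O)c1ccc(OCC=C)cc1OCC=C
A1 | alternative 1 | diethyl (2E,6E)-3,7,11-trimethyldodeca-2,6,10-trien-1-yl phosphate | CCOP(=O)(OCC)OC/C=C(\C)CC/C=C(\C)CCC=C(C)C
A2 | alternative 1 | 1-ethynyl-2,4-bis[(tert-butyldimethylsilyl)oxy]benzene | C#Cc1ccc(O[Si](C)(C)C(C)(C)C)cc1O[Si](C)(C)C(C)(C)C
A3 | alternative 1 | ({2,4-bis[(tert-butyldimethylsilyl)oxy]phenyl}ethynyl)bis(2-methylpropyl)aluminium | CC(C)C[Al](CC(C)C)C#Cc1ccc(O[Si](C)(C)C(C)(C)C)cc1O[Si](C)(C)C(C)(C)C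
A4 | alternative 1 | 1-[(3S,6E)-3-ethenyl-3,7,11-trimethyldodeca-6,10-dien-1-yn-1-yl]-2,4-bis[(tert-butyldimethylsilyl)oxy]benzene | C=C[C@](C)(CC/C=C(\C)CCC=C(C)C)C#Cc1ccc(O[Si](C)(C)C(C)(C)C)cc1O[Si](C)(C)C(C)(C)C
A5 | alternative 2 | (E)-β-farnesene, (6E)-7,11-dimethyl-3-methylidenedodeca-1,6,10-triene | C=CC(=C)CC/C=C(\C)CCC=C(C)C
A6 | alternative 2 | 1-[2,4-bis(methoxymethoxy)phenyl]-3-[(3E)-4,8-dimethylnona-3,7-dien-1-yl]-3-ethenylcyclobutan-1-ol (achiral; either ring diastereomer) | C=CC1(CC/C=C(\C)CCC=C(C)C)CC(O)(c2ccc(OCOC)cc2OCOC)C1
A7 | alternative 2 | (3R,6E)-1-[2,4-bis(methoxymethoxy)phenyl]-3-ethenyl-3,7,11-trimethyldodeca-6,10-dien-1-one | C=C[C@](C)(CC/C=C(\C)CCC=C(C)C)CC(=O)c1ccc(OCOC)cc1OCOC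
A8 | alternative 3 | tert-butyl[(3-ethenyl-3-methylpent-4-en-1-yl)oxy]dimethylsilane | C=CC(C)(C=C)CCO[Si](C)(C)C(C)(C)C
A9 | alternative 3 | (1E)-1-iodo-2,6-dimethylhepta-1,5-diene | I/C=C(\C)CCC=C(C)C
A10 | alternative 3 | tert-butyl{[(3R,6E)-3-ethenyl-3,7,11-trimethyldodeca-6,10-dien-1-yl]oxy}dimethylsilane | C=C[C@](C)(CC/C=C(\C)CCC=C(C)C)CCO[Si](C)(C)C(C)(C)C
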